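**Retrosynthetic overview**

1. Numbering: ring C1 (OMe), C2 (OH), C3 (OBz), C4 (OH), C5 (carrying C7H2OBz), C6 (=CH). The plan rests on the allylic carbinol C4(OH)–C5=C6 of the single cyclohexene ring and on the all-trans triad C1–C3, which is C2–C4 of D-xylose.
2. Last disconnection: the 4-methoxybenzyl (PMB) ether on O2 (DDQ), back to cyclohexenol 20.
3. Key disconnection C4–C5: intramolecular Nozaki–Hiyama–Kishi addition of the C5 (Z)-vinyl iodide to the C4 aldehyde of open-chain 17. This closes the only ring and sets C4.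
4. 17 comes from dioxane 15 by reductive acetal opening (PMB onto O2, primary OH freed) and oxidation. 15 comes from lactol 7 by a Z-selective α-iodo Wittig reaction, ester reduction and double benzoylation.
5. Lactol 7 comes from D-xylose (1) through the 1,4-lactone, its 3,5-O-(4-methoxybenzylidene) acetal and methylation of O2 (xylose numbering).

Key step: step 11

Remark: intermediates up to 17 carry D-xylose locants (xylose C1–C5 become ring C6, C1, C2, C3, C4), and the 4-methoxybenzylidene carbon is drawn as the (S) epimer expected at equilibrium (aryl equatorial); that centre is removed in step 9.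

**Route**

Step 1
Reactants: 1 D-xylose
Product: 3 D-xylono-1,4-lactone, via D-xylonic acid 2 (not isolated)
Conditions: Br2, BaCO3, H2O, 0 °C to rt; filter; concentrate from AcOH, 50 °C
Reagents that add atoms: none
Why: Bromine-water oxidation of the aldose gives the aldonic acid, which lactonises to the five-membered lactone on concentration from acid, with no stereocentre touched.

Step 2
Reactants: 3 D-xylono-1,4-lactone; 4 4-methoxybenzaldehyde dimethyl acetal
Product: 5 3,5-O-[(S)-4-methoxybenzylidene]-D-xylono-1,4-lactone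
Conditions: CSA (cat.), DMF, 50 °C, reduced pressure
Reagents that add atoms: 4-methoxybenzaldehyde dimethyl acetal (compound 4), COc1ccc(cc1)C(OC)OC
Why: Acid-catalysed transacetalisation closes a 1,3-dioxane across the cis-disposed O3 and O5 (the trans O2/O3 pair cannot bridge), leaving only O2–H free, and the acetal carbon should equilibrate to the epimer with the aryl group equatorial.

Step 3
Reactants: 5 3,5-O-[(S)-4-methoxybenzylidene]-D-xylono-1,4-lactone
Product: 6 3,5-O-[(S)-4-methoxybenzylidene]-2-O-methyl-D-xylono-1,4-lactone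
Conditions: MeI, Ag2O, 4 Å MS, MeCN, rt, dark
Reagents that add atoms: iodomethane, CI
Why: Purdie methylation etherifies the single free hydroxyl under non-basic conditions, so the lactone survives and C2 should not epimerise.

Step 4
Reactants: 6 3,5-O-[(S)-4-methoxybenzylidene]-2-O-methyl-D-xylono-1,4-lactone
Product: 7 3,5-O-[(S)-4-methoxybenzylidene]-2-O-methyl-D-xylofuranose (anomeric mixture)
Conditions: iBu2AlH (1.1 equiv), CH2Cl2, −78 °C; aq. potassium sodium tartrate
Reagents that add atoms: none
Why: Partial reduction of a lactone to the lactol by iBu2AlH stops at the tetrahedral aluminate at −78 °C, a temperature at which the arylidene acetal is not opened.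

Step 5
Reactants: 8 ethyl (triphenylphosphoranylidene)acetate
Product: 10 ethyl iodo(triphenylphosphoranylidene)acetate, via iodophosphonium iodide 9 (not isolated)
Conditions: I2, K2CO3, MeOH, 0 °C to rt
Reagents that add atoms: iodine, II
Why: Electrophilic α-iodination of the stabilised ylide gives the iodophosphonium salt, which carbonate deprotonates to the isolable α-iodo ylide.

Step 6
Reactants: 7 3,5-O-[(S)-4-methoxybenzylidene]-2-O-methyl-D-xylofuranose; 10 ethyl iodo(triphenylphosphoranylidene)acetate
Product: 12 ethyl (Z)-2,3-dideoxy-2-iodo-5,7-O-[(S)-4-methoxybenzylidene]-4-O-methyl-D-xylo-hept-2-enonate, via open-chain hydroxy aldehyde 11 (not isolated)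
Conditions: PhMe, 80 °C
Reagents that add atoms: iodo ylide (compound 10), CCOC(=O)C(I)=P(c1ccccc1)(c1ccccc1)c1ccccc1
Why: Wittig olefination of the lactol through its hydroxy-aldehyde tautomer with an ester-stabilised ylide should place the ester trans to the chain, so that iodine and chain are cis (Z), as the later ring closure requires.

Step 7
Reactants: 12 ethyl (Z)-2,3-dideoxy-2-iodo-5,7-O-[(S)-4-methoxybenzylidene]-4-O-methyl-D-xylo-hept-2-enonate
Product: 13 (Z)-2,3-dideoxy-2-iodo-5,7-O-[(S)-4-methoxybenzylidene]-4-O-methyl-D-xylo-hept-2-enitol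
Conditions: iBu2AlH (3.5 equiv), CH2Cl2, −78 °C; aq. potassium sodium tartrate
Reagents that add atoms: none
Why: 1,2-Reduction of the α,β-unsaturated ester by iBu2AlH gives the allylic alcohol at −78 °C without touching the vinyl iodide, the alkene geometry or the acetal.

Step 8
Reactants: 13 (Z)-2,3-dideoxy-2-iodo-5,7-O-[(S)-4-methoxybenzylidene]-4-O-methyl-D-xylo-hept-2-enitol; 14 benzoyl chloride
Product: 15 (Z)-1,6-di-O-benzoyl-2,3-dideoxy-2-iodo-5,7-O-[(S)-4-methoxybenzylidene]-4-O-methyl-D-xylo-hept-2-enitol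
Conditions: BzCl (2.5 equiv), pyridine, DMAP (cat.), CH2Cl2, 0 °C to rt
Reagents that add atoms: benzoyl chloride (compound 14), O=C(Cl)c1ccccc1
Why: DMAP-catalysed acylation of both free hydroxyls installs the two benzoates of the target (on O7 and on the future ring O3) in one operation, with retention at the secondary carbinol.

Step 9
Reactants: 15 (Z)-1,6-di-O-benzoyl-2,3-dideoxy-2-iodo-5,7-O-[(S)-4-methoxybenzylidene]-4-O-methyl-D-xylo-hept-2-enitol
Product: 16 (2Z,4S,5R,6R)-7-hydroxy-2-iodo-4-methoxy-5-[(4-methoxybenzyl)oxy]hept-2-ene-1,6-diyl dibenzoate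
Conditions: Et3SiH, PhBCl2, 4 Å MS, CH2Cl2, −78 °C; aq. NaHCO3
Reagents that add atoms: none
Why: In this regioselective reductive opening of an arylidene acetal, PhBCl2 should bind the less hindered primary oxygen, that C–O bond ionises and Et3SiH reduces the oxocarbenium ion, which leaves the PMB ether on the secondary oxygen and the primary alcohol free under conditions that spare benzoates.

Step 10
Reactants: 16 (2Z,4S,5R,6R)-7-hydroxy-2-iodo-4-methoxy-5-[(4-methoxybenzyl)oxy]hept-2-ene-1,6-diyl dibenzoate
Product: 17 (2Z,4S,5R,6S)-2-iodo-4-methoxy-5-[(4-methoxybenzyl)oxy]-7-oxohept-2-ene-1,6-diyl dibenzoate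
Conditions: Dess–Martin periodinane, CH2Cl2, 0 °C to rt; used at once
Reagents that add atoms: none
Why: Dess–Martin oxidation converts the primary alcohol to the aldehyde under near-neutral conditions that should neither epimerise the α-benzoyloxy centre nor eliminate the β-ether.

Step 11
Reactants: 17 (2Z,4S,5R,6S)-2-iodo-4-methoxy-5-[(4-methoxybenzyl)oxy]-7-oxohept-2-ene-1,6-diyl dibenzoate
Product: 20 [(3S,4R,5R,6S)-5-(benzoyloxy)-6-hydroxy-3-methoxy-4-[(4-methoxybenzyl)oxy]cyclohex-1-en-1-yl]methyl benzoate (the O2 PMB ether of the target), via vinylchromium dichloride 18 (not isolated), via chromium alkoxide 19 (not isolated)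
Conditions: CrCl2 (8 equiv), NiCl2 (2 mol %), degassed DMSO, 25 °C, 0.005 M; then H2O
Reagents that add atoms: none
Why: CrCl2 reduces NiCl2 to zerovalent nickel, which inserts into the C5–I bond with retention of the Z geometry and hands the vinyl group to trivalent chromium (18); this adds to the C4 aldehyde to give alkoxide 19, hydrolysed on work-up. The closest known reaction type is the intramolecular Nozaki–Hiyama–Kishi cyclisation of sugar-derived haloalkenyl aldehydes to cyclohexenols. The single ring, the cyclohexene, closes in the 6-exo-trig mode, C5 attacking the carbonyl carbon while its oxygen stays outside the ring. The new C4 centre should be controlled by a half-chair transition state in which the C1, C2 and C3 substituents are pseudo-equatorial, the forming C4–C5 bond lies anti to the C3–O bond and the bulky chromium-bound oxygen takes the pseudo-equatorial site, trans to the C3 benzoate (4S). The step needs chemoselectivity for the aldehyde over the two benzoates and over β-elimination of the allylic benzoate, which the weakly basic, ester-tolerant vinylchromium and the proximity of the aldehyde should secure, and ring closure over dimerisation, which the Z iodoalkene (metal and chain cis) and high dilution should secure.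

Step 12
Reactants: 20 [(3S,4R,5R,6S)-5-(benzoyloxy)-6-hydroxy-3-methoxy-4-[(4-methoxybenzyl)oxy]cyclohex-1-en-1-yl]methyl benzoate
Product: 21 [(3S,4R,5R,6S)-5-(benzoyloxy)-4,6-dihydroxy-3-methoxycyclohex-1-en-1-yl]methyl benzoate (target)
Conditions: DDQ, CH2Cl2/pH 7 buffer (18:1), 0 °C to rt
Reagents that add atoms: none
Why: Oxidative cleavage of the PMB ether by DDQ (benzylic hydride abstraction, then hydrolysis of the oxocarbenium ion) is neutral, so the benzoates should not migrate and the alkene, allylic alcohol and methyl ether should be untouched.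

**Compound list**

1 | D-xylose | O=C[C@H](O)[C@@H](O)[C@H](O)CO | starting material
2 | D-xylonic acid | OC(=O)[C@H](O)[C@@H](O)[C@H](O)CO | intermediate
3 | D-xylono-1,4-lactone | O=C1O[C@H](CO)[C@H](O)[C@H]1O | intermediate
4 | 4-methoxybenzaldehyde dimethyl acetal | COc1ccc(cc1)C(OC)OC | starting material
5 | 3,5-O-[(S)-4-methoxybenzylidene]-D-xylono-1,4-lactone | O=C1O[C@@H]2CO[C@H](c3ccc(OC)cc3)O[C@@H]2[C@H]1O | intermediate
6 | 3,5-O-[(S)-4-methoxybenzylidene]-2-O-methyl-D-xylono-1,4-lactone | O=C1O[C@@H]2CO[C@H](c3ccc(OC)cc3)O[C@@H]2[C@H]1OC | intermediate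
7 | 3,5-O-[(S)-4-methoxybenzylidene]-2-O-methyl-D-xylofuranose (anomeric mixture) | OC1O[C@@H]2CO[C@H](c3ccc(OC)cc3)O[C@@H]2[C@H]1OC | intermediate
8 | ethyl (triphenylphosphoranylidene)acetate | CCOC(=O)C=P(c1ccccc1)(c1ccccc1)c1ccccc1 | starting material
9 | [(ethoxycarbonyl)(iodo)methyl]triphenylphosphonium iodide | CCOC(=O)C(I)[P+](c1ccccc1)(c1ccccc1)c1ccccc1.[I-] | intermediate
10 | ethyl iodo(triphenylphosphoranylidene)acetate | CCOC(=O)C(I)=P(c1ccccc1)(c1ccccc1)c1ccccc1 | intermediate
11 | 3,5-O-[(S)-4-methoxybenzylidene]-2-O-methyl-aldehydo-D-xylose | O=C[C@H](OC)[C@H]1O[C@@H](c2ccc(OC)cc2)OC[C@H]1O | intermediate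
12 | ethyl (Z)-2,3-dideoxy-2-iodo-5,7-O-[(S)-4-methoxybenzylidene]-4-O-methyl-D-xylo-hept-2-enonate | CCOC(=O)/C(I)=C/[C@H](OC)[C@H]1O[C@@H](c2ccc(OC)cc2)OC[C@H]1O | intermediate
13 | (Z)-2,3-dideoxy-2-iodo-5,7-O-[(S)-4-methoxybenzylidene]-4-O-methyl-D-xylo-hept-2-enitol | OC/C(I)=C/[C@H](OC)[C@H]1O[C@@H](c2ccc(OC)cc2)OC[C@H]1O | intermediate
14 | benzoyl chloride | O=C(Cl)c1ccccc1 | starting material
15 | (Z)-1,6-di-O-benzoyl-2,3-dideoxy-2-iodo-5,7-O-[(S)-4-methoxybenzylidene]-4-O-methyl-D-xylo-hept-2-enitol | CO[C@@H](/C=C(\I)COC(=O)c1ccccc1)[C@H]1O[C@@H](c2ccc(OC)cc2)OC[C@H]1OC(=O)c1ccccc1 | intermediate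
16 | (2Z,4S,5R,6R)-7-hydroxy-2-iodo-4-methoxy-5-[(4-methoxybenzyl)oxy]hept-2-ene-1,6-diyl dibenzoate | CO[C@@H](/C=C(\I)COC(=O)c1ccccc1)[C@@H](OCc1ccc(OC)cc1)[C@H](OC(=O)c1ccccc1)CO | intermediate
17 | (2Z,4S,5R,6S)-2-iodo-4-methoxy-5-[(4-methoxybenzyl)oxy]-7-oxohept-2-ene-1,6-diyl dibenzoate | CO[C@@H](/C=C(\I)COC(=O)c1ccccc1)[C@@H](OCc1ccc(OC)cc1)[C@H](OC(=O)c1ccccc1)C=O | intermediate
18 | vinylchromium dichloride of 17 (CrCl2 on C5 in place of iodine, trivalent chromium) | CO[C@@H](/C=C(\[Cr](Cl)Cl)COC(=O)c1ccccc1)[C@@H](OCc1ccc(OC)cc1)[C@H](OC(=O)c1ccccc1)C=O | intermediate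
19 | dichlorochromium alkoxide of 20 (CrCl2 on the C4 oxygen, trivalent chromium) | CO[C@H]1C=C(COC(=O)c2ccccc2)[C@H](O[Cr](Cl)Cl)[C@@H](OC(=O)c2ccccc2)[C@@H]1OCc3ccc(OC)cc3 | intermediate
20 | [(3S,4R,5R,6S)-5-(benzoyloxy)-6-hydroxy-3-methoxy-4-[(4-methoxybenzyl)oxy]cyclohex-1-en-1-yl]methyl benzoate | CO[C@H]1C=C(COC(=O)c2ccccc2)[C@H](O)[C@@H](OC(=O)c2ccccc2)[C@@H]1OCc3ccc(OC)cc3 | intermediate
21 | [(3S,4R,5R,6S)-5-(benzoyloxy)-4,6-dihydroxy-3-methoxycyclohex-1-en-1-yl]methyl benzoate | CO[C@H]1C=C(COC(=O)c2ccccc2)[C@H](O)[C@@H](OC(=O)c2ccccc2)[C@@H]1O | target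

**Step count**

Total step count: 12. Longest linear sequence: 11 steps (steps 1–4 and 6–12 from D-xylose); step 5 prepares the ylide.

**Steps most likely to fail**

Step 11. The ring closure may show poor facial selectivity at C4, because the open-chain polar preference of an α-acyloxy aldehyde runs towards the 3,4-cis carbinol. Reductive loss of iodine or β-elimination of the allylic benzoate from the vinylchromium may also compete. The fallback sets C4 by hydride delivery instead of by the C–C bond formation. It sets out from 17: the cyclisation is run as described, and the carbinol mixture, rich in the C4 epimer of 20 F1, is oxidised with Dess–Martin periodinane (CH2Cl2, rt) to cyclohexenone F2. Luche reduction (NaBH4, CeCl3·7H2O, MeOH, −78 °C) should then deliver hydride axially to the half-chair and give the pseudo-equatorial alcohol trans to the C3 benzoate. The fallback comes back to the route at 20.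

Step 6. Olefination of the bicyclic lactol by the hindered, doubly stabilised ylide may be slow. The freed hydroxyl may add back to the iodoenoate (conjugate addition to a tetrahydrofuran), and prolonged heating may erode the Z geometry. The fallback uses an open-chain aldehyde with no free hydroxyl and sets out from lactone 6. Aminolysis (MeNHOMe·HCl, Me3Al, CH2Cl2) should give hydroxy Weinreb amide F3, and silylation (Et3SiCl, imidazole) triethylsilyl ether F4. Reduction with iBu2AlH at −78 °C should give aldehyde F5, which should react with ylide 10 at rt to give iodoenoate F6. iBu2AlH reduction should give allylic alcohol F7, and Bu4NF removes the silyl group. The fallback comes back to the route at 13.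

Step 9. The acetal opening may lose regiocontrol (PMB ending on the primary oxygen), the neighbouring benzoate may migrate to the liberated primary hydroxyl, or the boron Lewis acid may ionise the allylic ether. The fallback replaces the reductive opening by stepwise protection and sets out from 15. Mild hydrolysis of the acetal (AcOH/H2O/THF, rt) should give diol F8, and TBSCl/imidazole should silylate only the primary hydroxyl to give silyl ether F9. 4-Methoxybenzyl trichloroacetimidate with catalytic La(OTf)3 (PhMe, rt) should give PMB ether F10, and HF·pyridine removes the silyl group under acidic conditions that disfavour acyl migration. The fallback comes back to the route at 16.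

**Further compounds**

F1 | step 11 | C4 epimer of 20 (C4 hydroxyl cis to the C3 benzoate) | CO[C@H]1C=C(COC(=O)c2ccccc2)[C@@H](O)[C@@H](OC(=O)c2ccccc2)[C@@H]1OCc3ccc(OC)cc3
F2 | step 11 | C4 ketone of 20 (cyclohex-2-enone; C1 OMe, C2 OPMB and C3 OBz unchanged) | CO[C@H]1C=C(COC(=O)c2ccccc2)C(=O)[C@@H](OC(=O)c2ccccc2)[C@@H]1OCc3ccc(OC)cc3
F3 | step 6 | N-methoxy-N-methyl amide of 3,5-O-[(S)-4-methoxybenzylidene]-2-O-methyl-D-xylonic acid (4-OH free) | CON(C)C(=O)[C@H](OC)[C@H]1O[C@@H](c2ccc(OC)cc2)OC[C@H]1O
F4 | step 6 | 4-O-triethylsilyl ether of F3 | CON(C)C(=O)[C@H](OC)[C@H]1O[C@@H](c2ccc(OC)cc2)OC[C@H]1O[Si](CC)(CC)CC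
F5 | step 6 | 3,5-O-[(S)-4-methoxybenzylidene]-2-O-methyl-4-O-triethylsilyl-aldehydo-D-xylose | O=C[C@H](OC)[C@H]1O[C@@H](c2ccc(OC)cc2)OC[C@H]1O[Si](CC)(CC)CC
F6 | step 6 | 6-O-triethylsilyl ether of 12 | CCOC(=O)/C(I)=C/[C@H](OC)[C@H]1O[C@@H](c2ccc(OC)cc2)OC[C@H]1O[Si](CC)(CC)CC
F7 | step 6 | 6-O-triethylsilyl ether of 13 | OC/C(I)=C/[C@H](OC)[C@H]1O[C@@H](c2ccc(OC)cc2)OC[C@H]1O[Si](CC)(CC)CC
F8 | step 9 | (2Z,4S,5R,6R)-5,7-dihydroxy-2-iodo-4-methoxyhept-2-ene-1,6-diyl dibenzoate | CO[C@@H](/C=C(\I)COC(=O)c1ccccc1)[C@@H](O)[C@H](OC(=O)c1ccccc1)CO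
F9 | step 9 | 7-O-tert-butyldimethylsilyl ether of F8 | CO[C@@H](/C=C(\I)COC(=O)c1ccccc1)[C@@H](O)[C@H](OC(=O)c1ccccc1)CO[Si](C)(C)C(C)(C)C
F10 | step 9 | 7-O-tert-butyldimethylsilyl ether of 16 | CO[C@@H](/C=C(\I)COC(=O)c1ccccc1)[C@@H](OCc1ccc(OC)cc1)[C@H](OC(=O)c1ccccc1)CO[Si](C)(C)C(C)(C)C
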